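**Assumption:** cembrane numbering is used (C1 = ring-fusion olefinic carbon, C2 = CH–O, C3=C4, C7/C8 = epoxide, C11=C12, C15 = second carbon of the tetrasubstituted olefin, C16 = ring OCH2, C17 = CH2OAc). The SMILES reads as (2R,7R,8R), 3E, 11E. Hex-1-en-5-yne is taken as a catalogue chemical.

## Retrosynthetic overview

1. Target ⇐ triol 23: the 2,5-dihydrofuran is closed last by C2–O attack on an activated C16, and the other CH2 becomes CH2OAc. C15 carries two identical CH2O arms, so the C1=C15 olefin has no geometry to control.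
2. The 14-membered carbocycle ⇐ intramolecular B-alkyl Suzuki coupling, C14–C1 (terminal diene hydroboration onto a vinyl bromide).
3. Linear precursor ⇐ late Negishi sp3–sp2 union at C4–C5 of fragment A (C1–C4, C15–C18; C2 set by CBS reduction) and fragment B (C5–C14; epoxide set by Shi epoxidation).
4. A from dihydroxyacetone, CBr4, DMF and propynyl Grignard; B from hex-1-en-5-yne, ethylene oxide and two Wittig extensions.
5. Ring order: oxirane (fragment stage) → 14-membered carbocycle → 2,5-dihydrofuran.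

## Fragment A (C1–C4, C15–C18)

**Step 1**
Reactants: 1, 1,3-dihydroxyacetone (used as its dimer)
Product: 2, 1,3-bis[(tert-butyldimethylsilyl)oxy]propan-2-one
Conditions: TBSCl, imidazole, DMF, 0 → 23 °C
Reagents that add atoms: TBSCl, CC(C)(C)[Si](C)(C)Cl
Why: Standard silyl ether protection of both primary hydroxyls; the dimer cracks to monomer under the conditions.

**Step 2**
Reactants: 2
Product: 3, 1,1-dibromo-3-(TBSO)-2-[(TBSO)methyl]prop-1-ene
Conditions: CBr4, PPh3, CH2Cl2, 0 → 23 °C
Reagents that add atoms: carbon tetrabromide, BrC(Br)(Br)Br (supplies C1 and both Br)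
Why: Ramirez dibromo-olefination of an unhindered ketone; the two CH2OTBS arms are identical, so no olefin isomers arise.

**Step 3**
Reactants: 3
Product: 4, 2-bromo-4-(TBSO)-3-[(TBSO)methyl]but-2-enal
Conditions: n-BuLi (1.0 equiv), THF–Et2O, −105 °C; DMF; aq. NH4Cl
Reagents that add atoms: N,N-dimethylformamide, CN(C)C=O (supplies C2)
Why: Br/Li exchange gives a 1-bromo-1-lithioalkene carbenoid that is stable at this temperature and is formylated by DMF.

**Step 4**
Reactants: 4; 5, prop-1-yn-1-ylmagnesium bromide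
Product: 6, rac-5-bromo-7-(TBSO)-6-[(TBSO)methyl]hept-5-en-2-yn-4-ol
Conditions: THF, −78 → 0 °C
Reagents that add atoms: none (beyond 5)
Why: 1,2-Grignard addition to a non-enolisable α-bromo enal; the racemic carbinol is corrected in steps 5–6.

**Step 5**
Reactants: 6
Product: 7, 5-bromo-7-(TBSO)-6-[(TBSO)methyl]hept-5-en-2-yn-4-one
Conditions: Dess–Martin periodinane, NaHCO3, CH2Cl2, 0 °C
Reagents that add atoms: none
Why: Dess–Martin oxidation of a secondary propargylic alcohol; silyl ethers and the vinyl bromide are untouched.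

**Step 6**
Reactants: 7
Product: 8, (4R)-5-bromo-7-(TBSO)-6-[(TBSO)methyl]hept-5-en-2-yn-4-ol
Conditions: (S)-Me-CBS (1 equiv), catecholborane, toluene, −78 °C
Reagents that add atoms: none
Why: Corey–Bakshi–Shibata reduction; the twisted 1-bromoalkenyl group acts as the large substituent and the slender propynyl as the small one, so the (S)-catalyst gives the (R)-carbinol (C2 of the target).

**Step 7**
Reactants: 8
Product: 9, (4R)-5-bromo-4,7-bis(TBSO)-6-[(TBSO)methyl]hept-5-en-2-yne
Conditions: TBSOTf, 2,6-lutidine, CH2Cl2, −78 → 0 °C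
Reagents that add atoms: TBSOTf, CC(C)(C)[Si](C)(C)OS(=O)(=O)C(F)(F)F
Why: Silylation of the hindered secondary alcohol so that it survives the organometallic steps.

**Step 8**
Reactants: 9
Product: 10 (fragment A), (2E,4R)-5-bromo-2-iodo-4,7-bis(TBSO)-6-[(TBSO)methyl]hepta-2,5-diene
Conditions: Cp2Zr(H)Cl (2.5 equiv), THF, 23 → 45 °C; then I2, 0 °C
Reagents that add atoms: iodine, II
Why: syn-Hydrozirconation places Zr on the less hindered, methyl-bearing alkyne carbon (thermodynamic control with excess Schwartz reagent), and iodinolysis with retention gives the (E)-2-iodoalkene, which fixes the C3=C4 geometry.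

## Fragment B (C5–C14)

**Step 9**
Reactants: 11, hex-1-en-5-yne
Product: 12, (1E)-1-iodo-2-methylhexa-1,5-diene
Conditions: AlMe3, Cp2ZrCl2 (25 mol %), CH2Cl2, 0 → 23 °C; then I2, THF, −30 → 0 °C
Reagents that add atoms: trimethylaluminium, C[Al](C)C; iodine, II
Why: Negishi Zr-catalysed carboalumination adds Me–Al syn across the terminal alkyne (the alkene is far slower), and iodinolysis with retention gives the E iodide.

**Step 10**
Reactants: 12; 13, oxirane (ethylene oxide)
Product: 14, (3E)-4-methylocta-3,7-dien-1-ol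
Conditions: t-BuLi (2.1 equiv), Et2O, −78 °C; then oxirane, BF3·OEt2, −78 °C
Reagents that add atoms: none (beyond 13)
Why: I/Li exchange with retention, then BF3-assisted epoxide opening by the alkenyllithium, installs C5–C6 and keeps the E olefin.

**Step 11**
Reactants: 14
Product: 15, (5E)-8-chloro-5-methylocta-1,5-diene
Conditions: PPh3, NCS, THF, 0 → 23 °C
Reagents that add atoms: N-chlorosuccinimide, O=C1CCC(=O)N1Cl
Why: Appel-type chlorination; the primary chloride is inert to the oxidants and ylides that follow and avoids a free 3,4-epoxy alcohol.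

**Step 12**
Reactants: 15
Product: 16, (2R,3R)-2-(but-3-en-1-yl)-3-(2-chloroethyl)-2-methyloxirane
Conditions: D-fructose-derived Shi ketone (30 mol %), Oxone, K2CO3, Bu4NHSO4, MeCN–DMM / aq. borate buffer (pH 10.5), 0 °C
Reagents that add atoms: Oxone (potassium peroxymonosulfate), OOS(=O)(=O)[O-].[K+]
Why: Shi asymmetric epoxidation; the chiral dioxirane attacks the E-trisubstituted olefin through the spiro transition state to give the (R,R)-epoxide (C7, C8) and leaves the much less reactive monosubstituted alkene alone.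

**Step 13**
Reactants: 16
Product: 17, 3-[(2R,3R)-3-(2-chloroethyl)-2-methyloxiran-2-yl]propanal
Conditions: O3, NaHCO3, CH2Cl2–MeOH, −78 °C; then PPh3
Reagents that add atoms: ozone, O=[O+][O-]
Why: Ozonolysis of the only remaining alkene under buffered conditions; epoxide and chloride are inert.

**Step 14**
Reactants: 17
Product: 18, (2E)-5-[(2R,3R)-3-(2-chloroethyl)-2-methyloxiran-2-yl]-2-methylpent-2-enal
Conditions: Ph3P=C(Me)CHO, toluene, 80 °C
Reagents that add atoms: 2-(triphenylphosphoranylidene)propanal, CC(C=O)=P(c1ccccc1)(c1ccccc1)c1ccccc1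
Why: Wittig reaction with a stabilised ylide is E-selective (>95:5) and sets the C11=C12 geometry; the hindered product enal does not react further.

**Step 15**
Reactants: 18
Product: 19, (2R,3R)-3-(2-chloroethyl)-2-methyl-2-[(3E)-4-methylhexa-3,5-dien-1-yl]oxirane
Conditions: Ph3PCH3Br, KHMDS, THF, −78 → 0 °C
Reagents that add atoms: methyltriphenylphosphonium bromide, C[P+](c1ccccc1)(c1ccccc1)c1ccccc1.[Br-]
Why: Wittig methylenation of the enal gives the terminal 1,3-diene (C13=C14); a primary chloride tolerates the ylide at ≤ 0 °C.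

**Step 16**
Reactants: 19
Product: 20 (fragment B), (2R,3R)-3-(2-iodoethyl)-2-methyl-2-[(3E)-4-methylhexa-3,5-dien-1-yl]oxirane
Conditions: NaI, NaHCO3, acetone, reflux
Reagents that add atoms: sodium iodide, [Na+].[I-]
Why: Finkelstein exchange gives the iodide needed for zinc insertion; neutral iodide does not open the epoxide.

## Union, macrocyclisation and endgame

**Step 17**
Reactants: 20; 10
Product: 21, (2R,3R)-3-[(3E,5R)-6-bromo-5,8-bis(TBSO)-7-[(TBSO)methyl]-3-methylocta-3,6-dien-1-yl]-2-methyl-2-[(3E)-4-methylhexa-3,5-dien-1-yl]oxirane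
Conditions: 20, Zn dust (BrCH2CH2Br/TMSCl-activated), LiCl, THF, 35 °C; then 10, Pd(dppf)Cl2·CH2Cl2 (5 mol %), THF, 23 °C
Reagents that add atoms: none
Why: Negishi sp3–sp2 coupling forms C4–C5; the alkylzinc does not attack the epoxide, Pd inserts into the alkenyl C–I bond far faster than into the hindered tetrasubstituted C–Br bond, and olefin geometry is retained.

**Step 18**
Reactants: 21
Product: 22, (2R,3E,7R,8R,11E)-7,8-epoxy-2,16,17-tris(TBSO)cembra-1(15),3,11-triene
Conditions: 9-BBN, THF, 0 → 23 °C; then slow addition to Pd(dppf)Cl2·CH2Cl2 (20 mol %), AsPh3, Cs2CO3, DMF–THF–H2O, 50 °C, 2 mM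
Reagents that add atoms: none
Why: 9-BBN hydroborates only the monosubstituted diene terminus (anti-Markovnikov, boron on C14), and the intramolecular B-alkyl Suzuki–Miyaura coupling with the C1 bromide closes the 14-membered ring without creating a stereocenter.

**Step 19**
Reactants: 22
Product: 23, (2R,3E,7R,8R,11E)-7,8-epoxycembra-1(15),3,11-triene-2,16,17-triol
Conditions: TBAF, THF, 0 → 23 °C
Reagents that add atoms: none
Why: Fluoride desilylation of all three silyl ethers; epoxide and olefins are stable to basic fluoride.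

**Step 20**
Reactants: 23
Product: 24, lobophynin B
Conditions: MsCl (2.1 equiv), Et3N, CH2Cl2, −40 → 0 °C; then CsOAc, 18-crown-6, DMF, 23 °C (one pot)
Reagents that add atoms: cesium acetate, CC(=O)[O-].[Cs+]
Why: The two primary allylic hydroxyls are sulfonylated selectively, the C2–OH displaces the cis mesylate (5-exo-tet Williamson etherification, C2–O bond untouched so configuration is retained), and acetate displaces the remaining allylic mesylate by SN2; the two CH2 arms are equivalent, so either order converges on one product.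

## Compound list

1 | 1,3-dihydroxyacetone | OCC(=O)CO | starting material
2 | 1,3-bis(TBSO)propan-2-one | CC(C)(C)[Si](C)(C)OCC(=O)CO[Si](C)(C)C(C)(C)C | intermediate
3 | 1,1-dibromo-3-(TBSO)-2-[(TBSO)methyl]prop-1-ene | BrC(Br)=C(CO[Si](C)(C)C(C)(C)C)CO[Si](C)(C)C(C)(C)C | intermediate
4 | 2-bromo-4-(TBSO)-3-[(TBSO)methyl]but-2-enal | O=CC(Br)=C(CO[Si](C)(C)C(C)(C)C)CO[Si](C)(C)C(C)(C)C | intermediate
5 | prop-1-yn-1-ylmagnesium bromide | CC#C[Mg]Br | starting material
6 | rac-5-bromo-7-(TBSO)-6-[(TBSO)methyl]hept-5-en-2-yn-4-ol | CC#CC(O)C(Br)=C(CO[Si](C)(C)C(C)(C)C)CO[Si](C)(C)C(C)(C)C | intermediate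
7 | 5-bromo-7-(TBSO)-6-[(TBSO)methyl]hept-5-en-2-yn-4-one | CC#CC(=O)C(Br)=C(CO[Si](C)(C)C(C)(C)C)CO[Si](C)(C)C(C)(C)C | intermediate
8 | (4R)-5-bromo-7-(TBSO)-6-[(TBSO)methyl]hept-5-en-2-yn-4-ol | CC#C[C@@H](O)C(Br)=C(CO[Si](C)(C)C(C)(C)C)CO[Si](C)(C)C(C)(C)C | intermediate
9 | (4R)-5-bromo-4,7-bis(TBSO)-6-[(TBSO)methyl]hept-5-en-2-yne | CC#C[C@@H](O[Si](C)(C)C(C)(C)C)C(Br)=C(CO[Si](C)(C)C(C)(C)C)CO[Si](C)(C)C(C)(C)C | intermediate
10 | (2E,4R)-5-bromo-2-iodo-4,7-bis(TBSO)-6-[(TBSO)methyl]hepta-2,5-diene (fragment A) | I/C(C)=C/[C@@H](O[Si](C)(C)C(C)(C)C)C(Br)=C(CO[Si](C)(C)C(C)(C)C)CO[Si](C)(C)C(C)(C)C | intermediate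
11 | hex-1-en-5-yne | C=CCCC#C | starting material
12 | (1E)-1-iodo-2-methylhexa-1,5-diene | I/C=C(C)/CCC=C | intermediate
13 | oxirane | C1CO1 | starting material
14 | (3E)-4-methylocta-3,7-dien-1-ol | OCC/C=C(C)/CCC=C | intermediate
15 | (5E)-8-chloro-5-methylocta-1,5-diene | ClCC/C=C(C)/CCC=C | intermediate
16 | (2R,3R)-2-(but-3-en-1-yl)-3-(2-chloroethyl)-2-methyloxirane | C=CCC[C@@]1(C)O[C@@H]1CCCl | intermediate
17 | 3-[(2R,3R)-3-(2-chloroethyl)-2-methyloxiran-2-yl]propanal | O=CCC[C@@]1(C)O[C@@H]1CCCl | intermediate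
18 | (2E)-5-[(2R,3R)-3-(2-chloroethyl)-2-methyloxiran-2-yl]-2-methylpent-2-enal | O=C/C(C)=C/CC[C@@]1(C)O[C@@H]1CCCl | intermediate
19 | (2R,3R)-3-(2-chloroethyl)-2-methyl-2-[(3E)-4-methylhexa-3,5-dien-1-yl]oxirane | C=C/C(C)=C/CC[C@@]1(C)O[C@@H]1CCCl | intermediate
20 | (2R,3R)-3-(2-iodoethyl)-2-methyl-2-[(3E)-4-methylhexa-3,5-dien-1-yl]oxirane (fragment B) | C=C/C(C)=C/CC[C@@]1(C)O[C@@H]1CCI | intermediate
21 | linear bromo-tetraene epoxide, tris-TBS (C4–C5 coupled) | C=C/C(C)=C/CC[C@@]1(C)O[C@@H]1CC/C(C)=C/[C@@H](O[Si](C)(C)C(C)(C)C)C(Br)=C(CO[Si](C)(C)C(C)(C)C)CO[Si](C)(C)C(C)(C)C | intermediate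
22 | (2R,3E,7R,8R,11E)-7,8-epoxy-2,16,17-tris(TBSO)cembra-1(15),3,11-triene | CC(C)(C)[Si](C)(C)OCC(CO[Si](C)(C)C(C)(C)C)=C1CC/C(C)=C/CC[C@@]2(C)O[C@@H]2CC/C(C)=C/[C@H]1O[Si](C)(C)C(C)(C)C | intermediate
23 | (2R,3E,7R,8R,11E)-7,8-epoxycembra-1(15),3,11-triene-2,16,17-triol | OCC(CO)=C1CC/C(C)=C/CC[C@@]2(C)O[C@@H]2CC/C(C)=C/[C@H]1O | intermediate
24 | lobophynin B | CC(=O)OCC1=C2CC/C(C)=C/CC[C@@]3(C)O[C@@H]3CC/C(C)=C/[C@H]2OC1 | target

## Totals

Total steps: 20.
Longest linear sequence: 12 (steps 9–16 then 17–20; steps 1–8 then 17–20 is equally long), which is 60 % of the total.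

## Steps most likely to fail, with fallbacks

1. **Step 18, macrocyclic B-alkyl Suzuki.** Oxidative addition into the hindered tetrasubstituted C1–Br bond may be slow and lose to protodeboronation. Fallback: change the ring-closing bond. Install C14–C1 intermolecularly at the fragment stage, then close the ring at C2–C3 by a Nozaki–Hiyama–Kishi reaction (C3 alkenyl iodide onto the C2 enal), followed by oxidation and CBS reduction to set C2.

2. **Step 17, zinc insertion and Negishi union.** The trisubstituted epoxide may not tolerate the zinc halide, and the I/Br chemoselectivity may be imperfect. Fallback: join the fragments before epoxidation. Use B-alkyl Suzuki coupling of a 9-BBN adduct of the non-epoxidised C5=C6 terminal-olefin precursor with 10, then Shi-epoxidise C7=C8 on the coupled product (C3=C4 is deactivated by the allylic silyl ether) before building the diene.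

3. **Step 20, sulfonylation, cyclisation and acetolysis.** The bis-allylic C2–OH may be over-sulfonylated or ionise. Fallback: switch to π-allyl chemistry. Acetylate the two primary hydroxyls selectively, then run a Pd(0) Tsuji–Trost intramolecular O-allylation by the C2–OH, which gives 24 directly with the second acetate retained.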